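**Retrosynthetic overview**

1. The target is a cis-fused 3,7-dioxabicyclo[3.3.0]octan-2-one (lactone C1–C2(=O)–O3–C4–C5, ether ring C5–C6–O7–C8–C1, guaiacyl on C4, catechol ring on C8, both aryl groups on the convex face). The last operations are O-debenzylation and, before it, loss of a methoxycarbonyl group from C1, where reprotonation sets C1 through the cis ring fusion.
2. The lactone ring is closed second: a C4 alkoxide acylates the C1 ester cis to it (C2–O3). C4 is set by Felkin–Anh hydride reduction of the C4 aryl ketone, made from the C4 aldehyde, the guaiacyl Grignard reagent and an oxidation, because direct aryl addition is expected to favour the wrong C4 epimer.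
3. The C4 aldehyde is unmasked by ozonolysis of a vinyl group on C5.
4. The ether ring is closed first and is the feature on which the plan rests: the ring C5–C6–O7–C8–C1, with a geminal diester on C1, the aryl group on C8 and a vinyl group on C5, is the retron of an oxa-Michael addition (O7–C8) joined to an allylic alkylation (C1–C5). Racemic 2-vinyloxirane delivers O7, C6, C5 and the carbon that becomes C4; an arylidene malonate delivers C8, C1 and C2; zerovalent palladium with a chiral bisphosphine joins them.
5. The arylidene malonate comes from a Knoevenagel condensation of 3,4-bis(benzyloxy)benzaldehyde with dimethyl malonate.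

Key step: step 2

Assumption: the sense of induction in step 2 cannot be assigned with certainty in advance; the (R,R)-ligand L* = N,N'-[(1R,2R)-cyclohexane-1,2-diyl]bis[2-(diphenylphosphanyl)benzamide] is written, and its (S,S)-antipode would be used if the mirror-image oxolane forms.

**Route**

Step 1
Reactants: 1 3,4-bis(benzyloxy)benzaldehyde; 2 dimethyl malonate
Product: 3 dimethyl 2-[3,4-bis(benzyloxy)benzylidene]malonate
Conditions: piperidine (10 mol%), AcOH (10 mol%), toluene, reflux, Dean–Stark
Reagents that add atoms: none
Why: Knoevenagel condensation, in which piperidinium acetate mediates addition of the malonate to the aldehyde and azeotropic removal of water drives the dehydration; no stereochemical issue arises because the two ester groups are identical.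

Step 2
Reactants: 3 dimethyl 2-[3,4-bis(benzyloxy)benzylidene]malonate; 4 2-vinyloxirane (racemic)
Product: 5 dimethyl (2R,4R)-2-[3,4-bis(benzyloxy)phenyl]-4-ethenyloxolane-3,3-dicarboxylate (2,4-trans; any cis isomer is removed by chromatography)
Conditions: Pd2(dba)3·CHCl3 (2.5 mol%), (R,R)-L* (7.5 mol%), 4 (1.5 equiv), THF, 0 °C to rt
Reagents that add atoms: none
Why: Zerovalent palladium opens racemic 4 with inversion to a zwitterion (alkoxide plus π-allylpalladium cation), and the two diastereomeric allyl complexes should interconvert by π–σ–π isomerisation through the unsubstituted terminus before they are consumed, so that the racemate can funnel into one enantiomer (dynamic kinetic asymmetric transformation). The alkoxide adds reversibly to the β-carbon of 3 (bond O7–C8) and the malonate carbanion so formed attacks the internal allyl carbon anti to palladium (bond C1–C5); the closest known reaction type is the zerovalent-palladium-catalysed formal [3+2] annulation of vinyl epoxides with doubly activated alkenes. The oxolane ring closes in a 5-exo mode (the remaining alkene stays outside the ring), which the three-atom tether O7–C6–C5 enforces over the 7-endo alternative at the allyl terminus. C4 of the oxolane (C5 of the target) is set by the chiral ligand in the irreversible C–C bond formation. C2 of the oxolane (C8 of the target) is set relative to it: because the oxa-Michael step is reversible, both C8 epimers of the open adduct are available (Curtin–Hammett), and ring closure should run through the transition state that keeps the aryl group on the face away from the allyl–palladium unit, giving the 2,4-trans ring. The step therefore needs branched regioselectivity (secured by ring size), enantioselectivity (ligand) and trans diastereoselectivity (reversible first step plus the fully substituted C1 between the two centres), while the geminal diester gives the acceptor its electrophilicity and the carbanion its stability.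

Step 3
Reactants: 5 dimethyl (2R,4R)-2-[3,4-bis(benzyloxy)phenyl]-4-ethenyloxolane-3,3-dicarboxylate
Product: 7 dimethyl (2R,4R)-2-[3,4-bis(benzyloxy)phenyl]-4-formyloxolane-3,3-dicarboxylate, via ozonide 6 (not isolated)
Conditions: O3, CH2Cl2, −78 °C (Sudan Red 7B end point); then PPh3, −78 °C to rt
Reagents that add atoms: ozone, [O-][O+]=O
Why: Ozonolysis (Criegee cycloaddition, cycloreversion and recombination, then reductive cleavage of the ozonide by PPh3), in which the monosubstituted alkene reacts far faster than the alkoxy-substituted arenes so that dosing to the indicator end point should spare the benzyl ethers, and the neutral medium leaves the stereocentre next to the new aldehyde untouched.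

Step 4
Reactants: 7 dimethyl (2R,4R)-2-[3,4-bis(benzyloxy)phenyl]-4-formyloxolane-3,3-dicarboxylate; 8 1-(benzyloxy)-4-bromo-2-methoxybenzene
Product: 10 dimethyl (2R,4R)-2-[3,4-bis(benzyloxy)phenyl]-4-{[4-(benzyloxy)-3-methoxyphenyl](hydroxy)methyl}oxolane-3,3-dicarboxylate (both carbinol epimers, used crude), via Grignard reagent 9 (not isolated)
Conditions: 8, Mg, I2 (cat.), THF, 40 °C; then 7, THF, −78 °C; AcOH, −78 °C
Reagents that add atoms: none
Why: Grignard 1,2-addition, which at −78 °C should be much faster than attack on the two esters on the fully substituted carbon or removal of the α-proton, with a cold acidic quench to stop the alkoxide from lactonising; the carbinol centre forms without useful control (the Felkin–Anh model predicts mainly the epimer that would lead to the 4-epi lactone) and is therefore erased in step 5.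

Step 5
Reactants: 10 dimethyl (2R,4R)-2-[3,4-bis(benzyloxy)phenyl]-4-{[4-(benzyloxy)-3-methoxyphenyl](hydroxy)methyl}oxolane-3,3-dicarboxylate
Product: 11 dimethyl (2R,4R)-2-[3,4-bis(benzyloxy)phenyl]-4-[4-(benzyloxy)-3-methoxybenzoyl]oxolane-3,3-dicarboxylate
Conditions: Dess–Martin periodinane, CH2Cl2, 0 °C to rt
Reagents that add atoms: none
Why: Dess–Martin oxidation under near-neutral conditions converges both carbinol epimers on one aryl ketone without enolising it, which matters because base would endanger the α-stereocentre (C5 of the target) through epimerisation or β-elimination of the ring oxygen.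

Step 6
Reactants: 11 dimethyl (2R,4R)-2-[3,4-bis(benzyloxy)phenyl]-4-[4-(benzyloxy)-3-methoxybenzoyl]oxolane-3,3-dicarboxylate
Product: 13 methyl (1S,4S,5R,8R)-8-[3,4-bis(benzyloxy)phenyl]-4-[4-(benzyloxy)-3-methoxyphenyl]-2-oxo-3,7-dioxabicyclo[3.3.0]octane-1-carboxylate, via hydroxy diester 12 (not isolated)
Conditions: LiBH(s-Bu)3 (1.1 equiv), THF, −78 °C, then 0 °C; AcOH
Reagents that add atoms: none
Why: Felkin–Anh-controlled ketone reduction followed by lactonisation, in which the bulky hydride should attack anti to the fully substituted ring carbon C1 (the large α-substituent) and past the α-hydrogen to give the (S)-carbinol (C4 of the target), and on warming the lithium alkoxide acylates the only ester it can reach, the one cis to it on the oxolane, which closes the cis-fused γ-lactone with the aryl group on the convex face and makes C1 a defined quaternary stereocentre.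

Step 7
Reactants: 13 methyl (1S,4S,5R,8R)-8-[3,4-bis(benzyloxy)phenyl]-4-[4-(benzyloxy)-3-methoxyphenyl]-2-oxo-3,7-dioxabicyclo[3.3.0]octane-1-carboxylate
Product: 15 (1S,4S,5R,8S)-8-[3,4-bis(benzyloxy)phenyl]-4-[4-(benzyloxy)-3-methoxyphenyl]-3,7-dioxabicyclo[3.3.0]octan-2-one, via lithium carboxylate 14 (not isolated)
Conditions: LiCl (3 equiv), H2O (3 equiv), DMSO, 140 °C
Reagents that add atoms: none
Why: Krapcho dealkoxycarbonylation, in which chloride demethylates the ester by SN2 attack, the carboxylate loses CO2 and the lactone enolate is protonated by water on the only face that keeps the bicyclo[3.3.0] ring fusion cis, which sets C1 as (S); β-elimination of O7 from the enolate would be a retro-5-endo-trig process with the C8–O7 bond held near the nodal plane of the enolate and should therefore be slow.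

Step 8
Reactants: 15 (1S,4S,5R,8S)-8-[3,4-bis(benzyloxy)phenyl]-4-[4-(benzyloxy)-3-methoxyphenyl]-3,7-dioxabicyclo[3.3.0]octan-2-one
Product: 16 (1S,4S,5R,8S)-8-(3,4-dihydroxyphenyl)-4-(4-hydroxy-3-methoxyphenyl)-3,7-dioxabicyclo[3.3.0]octan-2-one (CNP0268159.1)
Conditions: H2 (1 atm), 10% Pd/C, EtOAc, rt, stopped when the benzyl ethers are consumed
Reagents that add atoms: none
Why: Catalytic hydrogenolysis, in which the three aryl benzyl ethers should be cleaved on Pd/C in aprotic ethyl acetate much faster than the secondary benzylic C4–O3 lactone bond and C8–O7 ether bond, so that the triphenol is released with all four stereocentres untouched.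

**Compound list**

1 | 3,4-bis(benzyloxy)benzaldehyde | O=Cc1ccc(OCc2ccccc2)c(OCc2ccccc2)c1 | starting material
2 | dimethyl malonate | COC(=O)CC(=O)OC | starting material
3 | dimethyl 2-[3,4-bis(benzyloxy)benzylidene]malonate | COC(=O)C(=Cc1ccc(OCc2ccccc2)c(OCc2ccccc2)c1)C(=O)OC | intermediate
4 | 2-vinyloxirane (racemic) | C=CC1CO1 | starting material
5 | dimethyl (2R,4R)-2-[3,4-bis(benzyloxy)phenyl]-4-ethenyloxolane-3,3-dicarboxylate | COC(=O)C1(C(=O)OC)[C@@H](C=C)CO[C@@H]1c1ccc(OCc2ccccc2)c(OCc2ccccc2)c1 | intermediate
6 | dimethyl (2R,4R)-2-[3,4-bis(benzyloxy)phenyl]-4-(1,2,4-trioxolan-3-yl)oxolane-3,3-dicarboxylate (ozonide, both configurations at the trioxolane carbon) | COC(=O)C1(C(=O)OC)[C@@H](C2OCOO2)CO[C@@H]1c1ccc(OCc2ccccc2)c(OCc2ccccc2)c1 | intermediate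
7 | dimethyl (2R,4R)-2-[3,4-bis(benzyloxy)phenyl]-4-formyloxolane-3,3-dicarboxylate | COC(=O)C1(C(=O)OC)[C@@H](C=O)CO[C@@H]1c1ccc(OCc2ccccc2)c(OCc2ccccc2)c1 | intermediate
8 | 1-(benzyloxy)-4-bromo-2-methoxybenzene | COc1cc(Br)ccc1OCc1ccccc1 | starting material
9 | [4-(benzyloxy)-3-methoxyphenyl]magnesium bromide | COc1cc([Mg]Br)ccc1OCc1ccccc1 | intermediate
10 | dimethyl (2R,4R)-2-[3,4-bis(benzyloxy)phenyl]-4-{[4-(benzyloxy)-3-methoxyphenyl](hydroxy)methyl}oxolane-3,3-dicarboxylate (both carbinol epimers) | COC(=O)C1(C(=O)OC)[C@@H](C(O)c2ccc(OCc3ccccc3)c(OC)c2)CO[C@@H]1c1ccc(OCc2ccccc2)c(OCc2ccccc2)c1 | intermediate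
11 | dimethyl (2R,4R)-2-[3,4-bis(benzyloxy)phenyl]-4-[4-(benzyloxy)-3-methoxybenzoyl]oxolane-3,3-dicarboxylate | COC(=O)C1(C(=O)OC)[C@@H](C(=O)c2ccc(OCc3ccccc3)c(OC)c2)CO[C@@H]1c1ccc(OCc2ccccc2)c(OCc2ccccc2)c1 | intermediate
12 | dimethyl (2R,4R)-2-[3,4-bis(benzyloxy)phenyl]-4-{(S)-[4-(benzyloxy)-3-methoxyphenyl](hydroxy)methyl}oxolane-3,3-dicarboxylate | COC(=O)C1(C(=O)OC)[C@@H]([C@H](O)c2ccc(OCc3ccccc3)c(OC)c2)CO[C@@H]1c1ccc(OCc2ccccc2)c(OCc2ccccc2)c1 | intermediate
13 | methyl (1S,4S,5R,8R)-8-[3,4-bis(benzyloxy)phenyl]-4-[4-(benzyloxy)-3-methoxyphenyl]-2-oxo-3,7-dioxabicyclo[3.3.0]octane-1-carboxylate | COc1cc([C@H]2OC(=O)[C@@]3(C(=O)OC)[C@@H]2CO[C@@H]3c2ccc(OCc4ccccc4)c(OCc4ccccc4)c2)ccc1OCc1ccccc1 | intermediate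
14 | lithium (1S,4S,5R,8R)-8-[3,4-bis(benzyloxy)phenyl]-4-[4-(benzyloxy)-3-methoxyphenyl]-2-oxo-3,7-dioxabicyclo[3.3.0]octane-1-carboxylate | [Li+].COc1cc([C@H]2OC(=O)[C@@]3(C(=O)[O-])[C@@H]2CO[C@@H]3c2ccc(OCc4ccccc4)c(OCc4ccccc4)c2)ccc1OCc1ccccc1 | intermediate
15 | (1S,4S,5R,8S)-8-[3,4-bis(benzyloxy)phenyl]-4-[4-(benzyloxy)-3-methoxyphenyl]-3,7-dioxabicyclo[3.3.0]octan-2-one | COc1cc([C@H]2OC(=O)[C@H]3[C@@H]2CO[C@@H]3c2ccc(OCc4ccccc4)c(OCc4ccccc4)c2)ccc1OCc1ccccc1 | intermediate
16 | (1S,4S,5R,8S)-8-(3,4-dihydroxyphenyl)-4-(4-hydroxy-3-methoxyphenyl)-3,7-dioxabicyclo[3.3.0]octan-2-one | COc1cc([C@H]2OC(=O)[C@H]3[C@@H]2CO[C@@H]3c2ccc(O)c(O)c2)ccc1O | target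

Total step count: 8. Longest linear sequence: 8 steps (1 to 16); the aryl bromide 8 enters in step 4 without a separate step.

**Steps most likely to fail**

Step 2. Ring closure may outrun equilibration of the diastereomeric allyl complexes, which would lower the enantiomeric purity, or it may run partly through the cis transition state, which would erode trans-selectivity. The fallback gives up asymmetric catalysis for resolution. It sets out from 3 and 4: the annulation is run with achiral Pd(PPh3)4 in THF, the cis isomers are removed on silica, and the racemic trans diester is resolved by preparative HPLC on a chiral stationary phase (amylose tris(3,5-dimethylphenylcarbamate)). This separates 5 from its mirror image, dimethyl (2S,4S)-2-[3,4-bis(benzyloxy)phenyl]-4-ethenyloxolane-3,3-dicarboxylate F1, which is discarded. The fallback comes back to the route at 5.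

Step 6. Hydride may be delivered to the wrong face of the ketone, since a transition state chelated through an ester carbonyl would reverse the Felkin–Anh preference; enolisation followed by β-elimination of the ring oxygen is a second hazard. The fallback replaces substrate control by catalyst control. It sets out from 11: asymmetric transfer hydrogenation with RuCl(p-cymene)[(S,S)-TsDPEN] in HCO2H/Et3N at rt, whose usual sense with aryl alkyl ketones gives the (S)-carbinol, should deliver 12, which is now isolated. Lactonisation with catalytic DBU in THF then gives 13, where the fallback comes back to the route. It makes no compound outside the list (F0).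

Step 8. Hydrogenolysis may not stop at the ether stage: cleavage of the benzylic C4–O3 lactone bond, and more slowly of C8–O7, would open the bicycle. The fallback replaces hydrogenolysis by Lewis-acid dealkylation with a cation scavenger. It sets out from 15: BCl3 and pentamethylbenzene in CH2Cl2 at −78 °C, then a methanol quench, should remove the three benzyl groups as benzylated scavenger and give 16 directly, where the fallback comes back to the route. It makes no compound outside the list (F0).

**Further compounds**

F1 | step 2 | dimethyl (2S,4S)-2-[3,4-bis(benzyloxy)phenyl]-4-ethenyloxolane-3,3-dicarboxylate | COC(=O)C1(C(=O)OC)[C@H](C=C)CO[C@H]1c1ccc(OCc2ccccc2)c(OCc2ccccc2)c1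
F0 | step 6 | none | none
F0 | step 8 | none | none
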